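## Analysis of the target

Putraflavone (33) is two flavone units joined by one biaryl bond. C3' of ring B of a 5-hydroxy-7-methoxyflavone (rings A, C, B) is bonded to C8'' of ring A'' of a 5'',7''-dihydroxyflavone whose ring B'' is a 4-methoxyphenyl group. The molecule has no stereocentre. The only stereo-relevant element is the C3'–C8'' axis, which carries three ortho substituents (C4'–OH, C7''–OH and the ring oxygen O1'').

The sensitive groups are four phenols (two chelated to the C4 and C4'' carbonyls), two aryl methyl ethers (C7–OMe and C4'''–OMe) that every late dealkylation must spare, and two γ-pyranones that hot alkali opens. Once C5''–OH is free, hot protic acid can open ring C'' and close it on the other oxygen, turning the 8''-aryl flavone into its 6''-aryl isomer.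

The synthesis is hard for two reasons. The biaryl bond links two electron-rich rings at a carbon (C8'') lying between two oxygen-bearing carbons, a crowded site for cross-coupling. Ring A'' is a phloroglucinol whose three oxygens must play three different roles.

The strategy rests on ring A'' (C4a'', C5'', C6'', C7'', C8'', C8a''), whose oxygens on C5'', C7'' and C8a'' are mutually meta around C8''. The oxygens on C7'' and C8a'' flank C8'' and are equivalent for pyranone closure. The oxygen on C5'' is para to C8'', and closure on it would give the 6''-aryl flavone. Ring A'' is therefore built from open-chain pieces so that each oxygen arrives in its own state: ethyl ether at C5'', silyl ether at C7'', free phenol at C8a''.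

## Retrosynthetic reasoning

**33 to 32.** The last disconnection cuts three O–benzyl bonds (C5, C4', C7'') and the O–ethyl bond at C5''. The ethyl group is peri to the C4'' carbonyl, so a chelating Lewis acid can remove it while the two methyl ethers, which have no carbonyl neighbour, stay. The forward step must release four phenols in one operation without ring opening.

**32 to 26 and 28.** The pyranone of the 7-methoxyflavone unit is cut at O1–C2 and at C2–C3. This leads through chalcone 30 back to aldehyde 26 and acetophenone 28. Two steps suffice for this ring, and the aldehyde carbon of ring B becomes C2. Acetophenone 28 comes from 27 by capping one of its two equivalent phenols, so that the condensation runs on a mono-phenoxide.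

**26 to 23.** These are functional-group changes only. The aldehyde is unmasked from the dioxolane of 25. The benzyl ether at C7'' replaces the silyl ether of 23, because a silyl ether on a 7-hydroxyflavone would not survive the alkaline condensation.

**23 to 17 and 18.** Ring C'' is cut at O1''–C2'' and at C4''–C3''. Ynone 21 and carbinol 20 lead back to salicylaldehyde 17 and alkyne 18, which brings in C2'', C3'' and ring B'' in one piece. Only the free C8a'' hydroxyl can close the ring, because the C5'' oxygen is an ethyl ether, so the 8''-aryl flavone is the only possible product.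

**17 to 15.** The C4a''–C4'' bond is cut. The forward reaction is a formylation delivered through the magnesium phenoxide, which reaches only the one free carbon ortho to the C8a'' hydroxyl. It runs under basic conditions that spare the acetal, the silyl ether and the benzyl ether.

**15 to 10 and 6.** This is the central disconnection. Three bonds of ring A'' are cut: C8''–C8a'', C6''–C7'' and C4a''–C8a''. The four carbons C8a'', C4a'', C5'' and C6'' come from cyclobutenone 10, which carries the ethoxy group. C8'' and C7'' come from ynol ether 6, which carries ring B and the silyloxy group. The forward reaction makes the whole phloroglucinol ring with its three oxygens already differentiated, and it places the hindered aryl group without any cross-coupling.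

**6 to 1.** The ynol ether is traced to ester 3 by one-carbon homologation through enolate 4 and ynolate 5. In this step ring B migrates from the ester carbon (the future C7'') to the new carbon (the future C8''), so the C3'–C8'' bond is formed by a 1,2-shift. Ester 3 comes from 1 by benzylation (2) and acetalisation, which protect the phenol and the aldehyde against the organolithium reagents.

**10 to 7 and 8.** The cyclobutenone is cut across two ring bonds into alkyne 7 and ketene 9. Ketene 9 is released from 8 in the flask.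

## Alternatives that were turned down

**Alternative 1:** ring B from a pyrone.

- **Disconnection:** C3'–C4' and C5'–C6' of ring B.
- **Forward key step:** methyl 2-oxo-3-(2,4,6-trimethoxyphenyl)-2H-pyran-5-carboxylate A1 reacts as an electron-poor diene with 1,1-dimethoxyethene A2. Decarboxylative cycloreversion and loss of one alkoxy group give methyl 4-methoxy-3-(2,4,6-trimethoxyphenyl)benzoate A3.
- **For it:** the orientation is fixed by the polarisation of both partners. The reaction is thermal and metal-free. The ester of A3 sits at C1', ready for flavone construction. On the reliability of the ring-forming step this alternative is stronger than the chosen strategy.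
- **Against it:** the biaryl bond must already exist in A1, so the hindered coupling to a 2,6-dioxygenated aryl group is only moved to an earlier and more fragile substrate. A3 carries four methyl ethers of the same kind. Three of them must later be cleaved, and the ortho and para oxygens of ring A'' are not distinguished, so the 8''-aryl against 6''-aryl question stays open.
- **Comparison:** the chosen strategy has a less certain key step, but that step forms the biaryl connection and differentiates the three oxygens at once.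

**Alternative 2:** ring B from a siloxydiene and an ethynylchromone.

- **Disconnection:** C2'–C3' and C1'–C6' of ring B.
- **Forward key step:** the diene 5,7-bis(benzyloxy)-8-[4-methoxy-2-(trimethylsilyloxy)buta-1,3-dienyl]-2-(4-methoxyphenyl)chromen-4-one A4 adds to 5-(benzyloxy)-2-ethynyl-7-methoxychromen-4-one A5. Loss of the methoxy group and desilylation give 5,5'',7''-tri-O-benzylputraflavone A6.
- **For it:** it is the most convergent plan. Both chromones are complete before the union, the C4' phenol appears free, and A6 needs only debenzylation. On convergence and on the length of the endgame it is clearly stronger than the chosen strategy.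
- **Against it:** the nucleophilic terminus of A4 carries a doubly ortho-substituted aryl group, which disfavours the reactive s-cis conformer and slows bond formation at that carbon. The silyl enol ether of A4 must be made next to a chromone, which is a Michael acceptor. A5 is a polymerisation-prone acceptor whose C2=C3 bond can compete with the alkyne. An 8-functionalised flavone is needed first.
- **Comparison:** the risk is spread over the synthesis of both partners and the cycloaddition. The chosen strategy reaches 6 and 10 in three steps and one step and keeps the risk in one reaction.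

**Alternative 3:** two acyl shifts on one biaryl diester.

- **Disconnection:** C2–C3 and C2''–C3'' of the two pyranones.
- **Forward key step:** excess strong amide base turns the biaryl diester A7 into two enolates. Each attacks its neighbouring aryl ester, giving the bis(1,3-diketone) A8.
- **For it:** Baker–Venkataraman chemistry is the most proven flavone construction. One operation sets both diketones, and everything after the biaryl is textbook chemistry. On precedent it is stronger than the chosen strategy.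
- **Against it:** A7 needs the hindered biaryl made by cross-coupling of two fully substituted arenes. The choice of which ring A'' oxygen carries the aroyl group must be made before A7, so the regiochemical problem is moved, not solved. The phenol to be aroylated is flanked by an acetyl and an aryl group. Two different esters and two enolates in one molecule allow intermolecular acyl crossover.
- **Comparison:** the chosen strategy builds ring A'' so that the 8''-aryl outcome follows from the mechanism, at the cost of a longer sequence after the key step.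

Key step: step 5

## Route

Remark on the chemistry (assumption): the C3'–C8'' axis is taken as freely rotating at room temperature, so no axial configuration is assigned, in line with the stereo-free structure of the target.

Step 1
Reactants: 1 methyl 5-formyl-2-hydroxybenzoate
Product: 2 methyl 2-(benzyloxy)-5-formylbenzoate
Conditions: BnBr, K2CO3, DMF, 60 °C
Reagents that add atoms: benzyl bromide, BrCc1ccccc1
Why: Williamson etherification of the phenoxide; the aldehyde and ester do not react with carbonate.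

Step 2
Reactants: 2 methyl 2-(benzyloxy)-5-formylbenzoate
Product: 3 methyl 2-(benzyloxy)-5-(1,3-dioxolan-2-yl)benzoate
Conditions: HOCH2CH2OH, p-TsOH·H2O (cat.), PhMe, reflux, Dean–Stark
Reagents that add atoms: ethylene glycol, OCCO
Why: Acid-catalysed acetalisation driven by water removal; the aldehyde must be masked against the organolithium reagents of steps 3 and 7.

Step 3
Reactants: 3 methyl 2-(benzyloxy)-5-(1,3-dioxolan-2-yl)benzoate
Product: 6 triisopropyl({[2-(benzyloxy)-5-(1,3-dioxolan-2-yl)phenyl]ethynyl}oxy)silane, via dibromoenolate 4 (not isolated), via ynolate 5 (not isolated)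
Conditions: CH2Br2, LiTMP, THF, −78 °C; LiHMDS, −78 °C; n-BuLi, −78 → 25 °C; TIPSCl, −78 → 0 °C
Reagents that add atoms: dibromomethane, BrCBr; triisopropylsilyl chloride, CC(C)[Si](Cl)(C(C)C)C(C)C
Why: Kowalski ester homologation: LiCHBr2 adds to the non-enolisable ester and base gives 4; bromine–lithium exchange then triggers the carbenoid 1,2-aryl shift to 5. The bulky silyl chloride should silylate the ynolate on oxygen, not on carbon.

Step 4
Reactants: 7 ethoxyacetylene; 8 acetyl chloride
Product: 10 3-ethoxycyclobut-2-en-1-one, via ketene 9 (not isolated)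
Conditions: Et3N, Et2O, 0 → 25 °C, slow addition of 8
Reagents that add atoms: none
Why: Dehydrochlorination of 8 gives ketene 9, which is trapped by the electron-rich alkyne in a (2+2) cycloaddition. The nucleophilic CH carbon of 7 bonds to the ketene carbonyl carbon, placing the ethoxy group at C3.

Step 5
Reactants: 10 3-ethoxycyclobut-2-en-1-one; 6 triisopropyl({[2-(benzyloxy)-5-(1,3-dioxolan-2-yl)phenyl]ethynyl}oxy)silane
Product: 15 2-[2-(benzyloxy)-5-(1,3-dioxolan-2-yl)phenyl]-5-ethoxy-3-(triisopropylsilyloxy)phenol, via vinylketene 11 (not isolated), via vinylcyclobutenone 12 (not isolated), via dienylketene 13 (not isolated), via cyclohexadienone 14 (not isolated)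
Conditions: 10 (1.2 equiv), PhMe, 80 °C then 110 °C, sealed tube, N2
Reagents that add atoms: none
Why: Danheiser benzannulation, whose closest known form is the reaction of cyclobutenones with trialkylsiloxyalkynes to give resorcinol monosilyl ethers. Heating opens 10 by four-electron electrocyclic ring opening to vinylketene 11. The aryl-bearing carbon of 6 attacks the ketene carbonyl carbon in a (2+2) cycloaddition that closes the four-membered ring of 12 and forms C8''–C8a'' and C6''–C7''. 12 reopens reversibly to dienylketene 13, which closes ring A'' by a thermal six-electron disrotatory electrocyclisation (C4a''–C8a''). Cyclohexadienone 14 then tautomerises to phenol 15. No stereocentre remains; the one in 12 is lost on ring opening. The step needs one selectivity, the orientation of the ketene–alkyne union. The oxygen lone pair of the ynol ether secures it by making the aryl-bearing carbon the nucleophile, so ring B ends between the free hydroxyl and the silyl ether and the ethoxy group ends para to it. The benzyl ether, dioxolane and silyl ether should be inert in neutral hot toluene.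

Step 6
Reactants: 15 2-[2-(benzyloxy)-5-(1,3-dioxolan-2-yl)phenyl]-5-ethoxy-3-(triisopropylsilyloxy)phenol
Product: 17 3-[2-(benzyloxy)-5-(1,3-dioxolan-2-yl)phenyl]-6-ethoxy-2-hydroxy-4-(triisopropylsilyloxy)benzaldehyde, via salicyl alcohol 16 (not isolated)
Conditions: MgCl2, Et3N, (CH2O)n, MeCN, reflux
Reagents that add atoms: formaldehyde (from paraformaldehyde), C=O
Why: Magnesium-mediated ortho-formylation (Casnati–Skattebøl): the magnesium phenoxide delivers formaldehyde to the only free ortho carbon (C4a'') to give 16, and hydride transfer to a second formaldehyde gives the aldehyde. The carbon para to the phenol is not reached, and the basic medium spares the acetal and both ethers.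

Step 7
Reactants: 17 3-[2-(benzyloxy)-5-(1,3-dioxolan-2-yl)phenyl]-6-ethoxy-2-hydroxy-4-(triisopropylsilyloxy)benzaldehyde; 18 1-ethynyl-4-methoxybenzene
Product: 20 1-{3-[2-(benzyloxy)-5-(1,3-dioxolan-2-yl)phenyl]-6-ethoxy-2-hydroxy-4-(triisopropylsilyloxy)phenyl}-3-(4-methoxyphenyl)prop-2-yn-1-ol (racemic), via lithium acetylide 19 (not isolated)
Conditions: 18 (3 equiv), n-BuLi, THF, −78 °C; then 17, −78 → 0 °C; aq. NH4Cl
Reagents that add atoms: none
Why: 1,2-Addition of a lithium acetylide to the aldehyde; one equivalent is consumed by the phenol and the excess adds. The new carbinol centre forms as a racemate and is removed by oxidation in step 8.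

Step 8
Reactants: 20 1-{3-[2-(benzyloxy)-5-(1,3-dioxolan-2-yl)phenyl]-6-ethoxy-2-hydroxy-4-(triisopropylsilyloxy)phenyl}-3-(4-methoxyphenyl)prop-2-yn-1-ol
Product: 21 1-{3-[2-(benzyloxy)-5-(1,3-dioxolan-2-yl)phenyl]-6-ethoxy-2-hydroxy-4-(triisopropylsilyloxy)phenyl}-3-(4-methoxyphenyl)prop-2-yn-1-one
Conditions: MnO2 (excess), CH2Cl2, 25 °C
Reagents that add atoms: none
Why: Neutral MnO2 oxidation of a benzylic, propargylic alcohol; the phenol should be spared, and the resulting ketone is hydrogen-bonded to it.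

Step 9
Reactants: 21 1-{3-[2-(benzyloxy)-5-(1,3-dioxolan-2-yl)phenyl]-6-ethoxy-2-hydroxy-4-(triisopropylsilyloxy)phenyl}-3-(4-methoxyphenyl)prop-2-yn-1-one
Product: 23 8-[2-(benzyloxy)-5-(1,3-dioxolan-2-yl)phenyl]-5-ethoxy-2-(4-methoxyphenyl)-7-(triisopropylsilyloxy)-4H-chromen-4-one, via enaminone 22 (not isolated)
Conditions: Et2NH, EtOH–THF, 25 → 50 °C
Reagents that add atoms: none
Why: Amine-mediated cyclisation of an ortho-hydroxyaryl ynone: conjugate addition of Et2NH gives enaminone 22, and the phenol then adds to the β-carbon and expels the amine (6-endo addition–elimination). This path should give the chromone and not the five-membered aurone.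

Step 10
Reactants: 23 8-[2-(benzyloxy)-5-(1,3-dioxolan-2-yl)phenyl]-5-ethoxy-2-(4-methoxyphenyl)-7-(triisopropylsilyloxy)-4H-chromen-4-one
Product: 25 7-(benzyloxy)-8-[2-(benzyloxy)-5-(1,3-dioxolan-2-yl)phenyl]-5-ethoxy-2-(4-methoxyphenyl)-4H-chromen-4-one, via cesium phenoxide 24 (not isolated)
Conditions: CsF, BnBr, DMF, 25 °C
Reagents that add atoms: benzyl bromide, BrCc1ccccc1
Why: Fluoride cleaves the aryl silyl ether to phenoxide 24, which is benzylated in the same flask (Williamson). Any material that lost its silyl group in step 9 converges on the same product.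

Step 11
Reactants: 25 7-(benzyloxy)-8-[2-(benzyloxy)-5-(1,3-dioxolan-2-yl)phenyl]-5-ethoxy-2-(4-methoxyphenyl)-4H-chromen-4-one
Product: 26 4-(benzyloxy)-3-[7-(benzyloxy)-5-ethoxy-2-(4-methoxyphenyl)-4-oxo-4H-chromen-8-yl]benzaldehyde
Conditions: 2 M HCl, THF, 25 °C
Reagents that add atoms: water, O
Why: Acid-catalysed acetal hydrolysis; the flavone and the benzyl, ethyl and methyl ethers are stable to dilute acid at room temperature.

Step 12
Reactants: 27 1-(2,6-dihydroxy-4-methoxyphenyl)ethan-1-one
Product: 28 1-[2-(benzyloxy)-6-hydroxy-4-methoxyphenyl]ethan-1-one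
Conditions: BnBr (1.0 equiv), K2CO3, acetone, reflux
Reagents that add atoms: benzyl bromide, BrCc1ccccc1
Why: Williamson mono-benzylation; after the first alkylation the remaining hydroxyl is locked in a hydrogen bond to the carbonyl and should not react under these mild conditions.

Step 13
Reactants: 26 4-(benzyloxy)-3-[7-(benzyloxy)-5-ethoxy-2-(4-methoxyphenyl)-4-oxo-4H-chromen-8-yl]benzaldehyde; 28 1-[2-(benzyloxy)-6-hydroxy-4-methoxyphenyl]ethan-1-one
Product: 30 (E)-1-[2-(benzyloxy)-6-hydroxy-4-methoxyphenyl]-3-{4-(benzyloxy)-3-[7-(benzyloxy)-5-ethoxy-2-(4-methoxyphenyl)-4-oxo-4H-chromen-8-yl]phenyl}prop-2-en-1-one, via aldol 29 (not isolated)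
Conditions: KOH (aq.), EtOH–THF, 25 °C; then dilute HCl
Reagents that add atoms: none
Why: Claisen–Schmidt condensation: the enolate of 28 adds to the non-enolisable aldehyde to give aldol 29, and E1cB dehydration gives the conjugated enone. The E geometry is the thermodynamic one.

Step 14
Reactants: 30 (E)-1-[2-(benzyloxy)-6-hydroxy-4-methoxyphenyl]-3-{4-(benzyloxy)-3-[7-(benzyloxy)-5-ethoxy-2-(4-methoxyphenyl)-4-oxo-4H-chromen-8-yl]phenyl}prop-2-en-1-one
Product: 32 5-(benzyloxy)-2-{4-(benzyloxy)-3-[7-(benzyloxy)-5-ethoxy-2-(4-methoxyphenyl)-4-oxo-4H-chromen-8-yl]phenyl}-7-methoxy-4H-chromen-4-one, via flavanone 31 (not isolated)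
Conditions: I2 (cat.), DMSO, 130 °C
Reagents that add atoms: none
Why: Iodine–DMSO oxidative cyclisation of a 2'-hydroxychalcone: oxa-Michael closure gives flavanone 31, and α-iodination with loss of HI gives the flavone while DMSO reoxidises the iodide. Any flavanone already formed in step 13 converges here.

Step 15
Reactants: 32 5-(benzyloxy)-2-{4-(benzyloxy)-3-[7-(benzyloxy)-5-ethoxy-2-(4-methoxyphenyl)-4-oxo-4H-chromen-8-yl]phenyl}-7-methoxy-4H-chromen-4-one
Product: 33 putraflavone, 5-hydroxy-2-{4-hydroxy-3-[5,7-dihydroxy-2-(4-methoxyphenyl)-4-oxo-4H-chromen-8-yl]phenyl}-7-methoxy-4H-chromen-4-one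
Conditions: BCl3 (excess), C6HMe5, CH2Cl2, −78 → 25 °C; then H2O
Reagents that add atoms: none
Why: Lewis-acid dealkylation: BCl3 cleaves the three benzyl ethers, with pentamethylbenzene trapping the benzyl cations. The ethyl ether peri to the C4'' carbonyl is cleaved through a six-membered boron chelate by chloride attack on the ethyl group; the methyl ethers at C7 and C4''' have no carbonyl neighbour and should stay.

## Compound list

1 | methyl 5-formyl-2-hydroxybenzoate (methyl 5-formylsalicylate) | COC(=O)c1cc(C=O)ccc1O | starting material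
2 | methyl 2-(benzyloxy)-5-formylbenzoate | COC(=O)c1cc(C=O)ccc1OCc1ccccc1 | intermediate
3 | methyl 2-(benzyloxy)-5-(1,3-dioxolan-2-yl)benzoate | COC(=O)c1cc(C2OCCO2)ccc1OCc1ccccc1 | intermediate
4 | lithium 1-[2-(benzyloxy)-5-(1,3-dioxolan-2-yl)phenyl]-2,2-dibromoethen-1-olate (not isolated) | [Li+].[O-]C(=C(Br)Br)c1cc(C2OCCO2)ccc1OCc1ccccc1 | intermediate
5 | lithium 2-[2-(benzyloxy)-5-(1,3-dioxolan-2-yl)phenyl]ethyn-1-olate (not isolated) | [Li+].[O-]C#Cc1cc(C2OCCO2)ccc1OCc1ccccc1 | intermediate
6 | triisopropyl({[2-(benzyloxy)-5-(1,3-dioxolan-2-yl)phenyl]ethynyl}oxy)silane | CC(C)[Si](OC#Cc1cc(C2OCCO2)ccc1OCc1ccccc1)(C(C)C)C(C)C | intermediate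
7 | ethoxyacetylene | C#COCC | starting material
8 | acetyl chloride | CC(Cl)=O | starting material
9 | ketene (not isolated) | C=C=O | intermediate
10 | 3-ethoxycyclobut-2-en-1-one | CCOC1=CC(=O)C1 | intermediate
11 | 3-ethoxybuta-1,3-dien-1-one (not isolated) | C=C(OCC)C=C=O | intermediate
12 | 2-[2-(benzyloxy)-5-(1,3-dioxolan-2-yl)phenyl]-4-(1-ethoxyethenyl)-3-(triisopropylsilyloxy)cyclobut-2-en-1-one (racemic, not isolated) | C=C(OCC)C1C(=O)C(-c2cc(C3OCCO3)ccc2OCc2ccccc2)=C1O[Si](C(C)C)(C(C)C)C(C)C | intermediate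
13 | 2-[2-(benzyloxy)-5-(1,3-dioxolan-2-yl)phenyl]-5-ethoxy-3-(triisopropylsilyloxy)hexa-1,3,5-trien-1-one, C2 and C5 cis about C3=C4 (not isolated) | C=C(OCC)/C=C(/O[Si](C(C)C)(C(C)C)C(C)C)C(=C=O)c1cc(C2OCCO2)ccc1OCc1ccccc1 | intermediate
14 | 2-[2-(benzyloxy)-5-(1,3-dioxolan-2-yl)phenyl]-5-ethoxy-3-(triisopropylsilyloxy)cyclohexa-2,4-dien-1-one (not isolated) | O=C1CC(OCC)=CC(O[Si](C(C)C)(C(C)C)C(C)C)=C1c1cc(C2OCCO2)ccc1OCc1ccccc1 | intermediate
15 | 2-[2-(benzyloxy)-5-(1,3-dioxolan-2-yl)phenyl]-5-ethoxy-3-(triisopropylsilyloxy)phenol | Oc1cc(OCC)cc(O[Si](C(C)C)(C(C)C)C(C)C)c1-c1cc(C2OCCO2)ccc1OCc1ccccc1 | intermediate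
16 | 2-[2-(benzyloxy)-5-(1,3-dioxolan-2-yl)phenyl]-5-ethoxy-6-(hydroxymethyl)-3-(triisopropylsilyloxy)phenol (as its magnesium salt, not isolated) | OCc1c(OCC)cc(O[Si](C(C)C)(C(C)C)C(C)C)c(-c2cc(C3OCCO3)ccc2OCc2ccccc2)c1O | intermediate
17 | 3-[2-(benzyloxy)-5-(1,3-dioxolan-2-yl)phenyl]-6-ethoxy-2-hydroxy-4-(triisopropylsilyloxy)benzaldehyde | O=Cc1c(OCC)cc(O[Si](C(C)C)(C(C)C)C(C)C)c(-c2cc(C3OCCO3)ccc2OCc2ccccc2)c1O | intermediate
18 | 1-ethynyl-4-methoxybenzene | C#Cc1ccc(OC)cc1 | starting material
19 | lithium (4-methoxyphenyl)acetylide (not isolated) | [Li+].[C-]#Cc1ccc(OC)cc1 | intermediate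
20 | 1-{3-[2-(benzyloxy)-5-(1,3-dioxolan-2-yl)phenyl]-6-ethoxy-2-hydroxy-4-(triisopropylsilyloxy)phenyl}-3-(4-methoxyphenyl)prop-2-yn-1-ol (racemic) | OC(C#Cc1ccc(OC)cc1)c1c(OCC)cc(O[Si](C(C)C)(C(C)C)C(C)C)c(-c2cc(C3OCCO3)ccc2OCc2ccccc2)c1O | intermediate
21 | 1-{3-[2-(benzyloxy)-5-(1,3-dioxolan-2-yl)phenyl]-6-ethoxy-2-hydroxy-4-(triisopropylsilyloxy)phenyl}-3-(4-methoxyphenyl)prop-2-yn-1-one | O=C(C#Cc1ccc(OC)cc1)c1c(OCC)cc(O[Si](C(C)C)(C(C)C)C(C)C)c(-c2cc(C3OCCO3)ccc2OCc2ccccc2)c1O | intermediate
22 | 1-{3-[2-(benzyloxy)-5-(1,3-dioxolan-2-yl)phenyl]-6-ethoxy-2-hydroxy-4-(triisopropylsilyloxy)phenyl}-3-(diethylamino)-3-(4-methoxyphenyl)prop-2-en-1-one (either alkene geometry, not isolated) | CCN(CC)C(=CC(=O)c1c(OCC)cc(O[Si](C(C)C)(C(C)C)C(C)C)c(-c2cc(C3OCCO3)ccc2OCc2ccccc2)c1O)c1ccc(OC)cc1 | intermediate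
23 | 8-[2-(benzyloxy)-5-(1,3-dioxolan-2-yl)phenyl]-5-ethoxy-2-(4-methoxyphenyl)-7-(triisopropylsilyloxy)-4H-chromen-4-one | COc1ccc(-c2cc(=O)c3c(OCC)cc(O[Si](C(C)C)(C(C)C)C(C)C)c(-c4cc(C5OCCO5)ccc4OCc4ccccc4)c3o2)cc1 | intermediate
24 | cesium 8-[2-(benzyloxy)-5-(1,3-dioxolan-2-yl)phenyl]-5-ethoxy-2-(4-methoxyphenyl)-4-oxo-4H-chromen-7-olate (not isolated) | COc1ccc(-c2cc(=O)c3c(OCC)cc([O-])c(-c4cc(C5OCCO5)ccc4OCc4ccccc4)c3o2)cc1.[Cs+] | intermediate
25 | 7-(benzyloxy)-8-[2-(benzyloxy)-5-(1,3-dioxolan-2-yl)phenyl]-5-ethoxy-2-(4-methoxyphenyl)-4H-chromen-4-one | COc1ccc(-c2cc(=O)c3c(OCC)cc(OCc4ccccc4)c(-c4cc(C5OCCO5)ccc4OCc4ccccc4)c3o2)cc1 | intermediate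
26 | 4-(benzyloxy)-3-[7-(benzyloxy)-5-ethoxy-2-(4-methoxyphenyl)-4-oxo-4H-chromen-8-yl]benzaldehyde | COc1ccc(-c2cc(=O)c3c(OCC)cc(OCc4ccccc4)c(-c4cc(C=O)ccc4OCc4ccccc4)c3o2)cc1 | intermediate
27 | 1-(2,6-dihydroxy-4-methoxyphenyl)ethan-1-one | CC(=O)c1c(O)cc(OC)cc1O | starting material
28 | 1-[2-(benzyloxy)-6-hydroxy-4-methoxyphenyl]ethan-1-one | CC(=O)c1c(O)cc(OC)cc1OCc1ccccc1 | intermediate
29 | 1-[2-(benzyloxy)-6-hydroxy-4-methoxyphenyl]-3-{4-(benzyloxy)-3-[7-(benzyloxy)-5-ethoxy-2-(4-methoxyphenyl)-4-oxo-4H-chromen-8-yl]phenyl}-3-hydroxypropan-1-one (racemic, not isolated) | COc1ccc(-c2cc(=O)c3c(OCC)cc(OCc4ccccc4)c(-c4cc(C(O)CC(=O)c5c(O)cc(OC)cc5OCc5ccccc5)ccc4OCc4ccccc4)c3o2)cc1 | intermediate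
30 | (E)-1-[2-(benzyloxy)-6-hydroxy-4-methoxyphenyl]-3-{4-(benzyloxy)-3-[7-(benzyloxy)-5-ethoxy-2-(4-methoxyphenyl)-4-oxo-4H-chromen-8-yl]phenyl}prop-2-en-1-one | COc1ccc(-c2cc(=O)c3c(OCC)cc(OCc4ccccc4)c(-c4cc(/C=C/C(=O)c5c(O)cc(OC)cc5OCc5ccccc5)ccc4OCc4ccccc4)c3o2)cc1 | intermediate
31 | 5-(benzyloxy)-2-{4-(benzyloxy)-3-[7-(benzyloxy)-5-ethoxy-2-(4-methoxyphenyl)-4-oxo-4H-chromen-8-yl]phenyl}-7-methoxy-2,3-dihydro-4H-chromen-4-one (racemic, not isolated) | COc1ccc(-c2cc(=O)c3c(OCC)cc(OCc4ccccc4)c(-c4cc(C5CC(=O)c6c(OCc7ccccc7)cc(OC)cc6O5)ccc4OCc4ccccc4)c3o2)cc1 | intermediate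
32 | 5-(benzyloxy)-2-{4-(benzyloxy)-3-[7-(benzyloxy)-5-ethoxy-2-(4-methoxyphenyl)-4-oxo-4H-chromen-8-yl]phenyl}-7-methoxy-4H-chromen-4-one | COc1ccc(-c2cc(=O)c3c(OCC)cc(OCc4ccccc4)c(-c4cc(-c5cc(=O)c6c(OCc7ccccc7)cc(OC)cc6o5)ccc4OCc4ccccc4)c3o2)cc1 | intermediate
33 | putraflavone | COc1ccc(-c2cc(=O)c3c(O)cc(O)c(-c4cc(-c5cc(=O)c6c(O)cc(OC)cc6o5)ccc4O)c3o2)cc1 | target

## Step count and risks

Total step count: 15. Longest linear sequence: 13 steps (steps 1–3, 5–11, 13–15). Steps 4 and 12 are side branches.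

Least certain steps:

**Step 5 (key step).** Capture of vinylketene 11 by the ortho-substituted aryl ynol ether may be slow. The ketene could then oligomerise or acylate the product phenol. The siloxyalkyne may also decompose on heating, by silyl migration to carbon or by hydrolysis.

Fallback: the C3'–C8'' bond is made by Suzuki–Miyaura coupling. The fallback sets out from 3 and comes back at 25.
- Saponification (LiOH, THF–H2O) should give 2-(benzyloxy)-5-(1,3-dioxolan-2-yl)benzoic acid F1.
- Decarboxylative ipso-iodination (I2, K3PO4, MeCN, heat), of the kind known for ortho-alkoxybenzoic acids, should give 2-[4-(benzyloxy)-3-iodophenyl]-1,3-dioxolane F2.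
- Miyaura borylation (bis(pinacolato)diboron, PdCl2(dppf), KOAc, dioxane) should give 2-[2-(benzyloxy)-5-(1,3-dioxolan-2-yl)phenyl]-4,4,5,5-tetramethyl-1,3,2-dioxaborolane F3.
- The partner comes from purchased acacetin F4. Benzylation of the more acidic C7 hydroxyl (BnBr, K2CO3, acetone) gives 7-(benzyloxy)-5-hydroxy-2-(4-methoxyphenyl)-4H-chromen-4-one F5.
- Ethylation of the chelated hydroxyl (EtI, K2CO3, DMF, 60 °C) gives 7-(benzyloxy)-5-ethoxy-2-(4-methoxyphenyl)-4H-chromen-4-one F6.
- Iodination (N-iodosuccinimide, CF3CO2H cat., MeCN), expected at C8 once both oxygens are alkylated, gives 7-(benzyloxy)-5-ethoxy-8-iodo-2-(4-methoxyphenyl)-4H-chromen-4-one F7.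
- Coupling of F3 with F7 (Pd(PPh3)4, K3PO4, dioxane–H2O, 90 °C) should give 25.

This fallback gives up the mechanistic guarantee of the oxygen pattern and relies on the C8 preference of the iodination.

**Step 3.** The aryl migration may be incomplete. n-BuLi may deprotonate the benzylic positions of the benzyl ether or the acetal. The ynolate may be silylated on carbon, giving a silylketene.

Fallback: the ynolate is made by oxidising an acetylide. The fallback sets out from 3 and comes back at 6 through 5.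
- LiAlH4 (THF, 0 °C) gives [2-(benzyloxy)-5-(1,3-dioxolan-2-yl)phenyl]methanol F8.
- MnO2 (CH2Cl2) gives 2-(benzyloxy)-5-(1,3-dioxolan-2-yl)benzaldehyde F9.
- The Ohira–Bestmann reagent (dimethyl (1-diazo-2-oxopropyl)phosphonate, K2CO3, MeOH) gives 2-[4-(benzyloxy)-3-ethynylphenyl]-1,3-dioxolane F10.
- Deprotonation (n-BuLi, THF, −78 °C) and oxidation of the acetylide with lithium tert-butyl peroxide (from t-BuOOH and LiHMDS) should give ynolate 5, which is silylated with TIPSOTf to 6.

**Step 4.** Ketene made from 8 and Et3N may dimerise or be consumed by acylammonium chemistry before alkyne 7 traps it. The product is also volatile and sensitive to acid.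

Fallback: dichloroketene is used as a more reactive ketene. The fallback sets out from 7 and comes back at 10.
- Dichloroketene from Cl3CCOCl and zinc–copper couple (Et2O) should add to 7 to give 4,4-dichloro-3-ethoxycyclobut-2-en-1-one F11.
- Reductive dechlorination (Zn, AcOH, TMEDA, EtOH, 0 °C) should give 10.

**Step 7 (with steps 8 and 9).** Once the ortho phenoxide has formed, the electron-rich aldehyde is a poor electrophile, so acetylide addition may stall. Carbinol 20 may ionise to a quinone methide on work-up. In step 9 a competing five-ring closure would give an aurone.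

Fallback: ring C'' is made by Baker–Venkataraman chemistry, which cannot give an aurone. The fallback sets out from 17 and comes back at 26.
- MeMgBr (3 equiv, THF, 0 °C), a harder nucleophile, should give 2-[2-(benzyloxy)-5-(1,3-dioxolan-2-yl)phenyl]-5-ethoxy-6-(1-hydroxyethyl)-3-(triisopropylsilyloxy)phenol F12 (racemic).
- MnO2 gives 1-{3-[2-(benzyloxy)-5-(1,3-dioxolan-2-yl)phenyl]-6-ethoxy-2-hydroxy-4-(triisopropylsilyloxy)phenyl}ethan-1-one F13.
- 4-Methoxybenzoyl chloride (pyridine, DMAP) gives 2-acetyl-6-[2-(benzyloxy)-5-(1,3-dioxolan-2-yl)phenyl]-3-ethoxy-5-(triisopropylsilyloxy)phenyl 4-methoxybenzoate F14.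
- LiHMDS (THF, −78 → 0 °C) effects the acyl shift to 1-{3-[2-(benzyloxy)-5-(1,3-dioxolan-2-yl)phenyl]-6-ethoxy-2-hydroxy-4-(triisopropylsilyloxy)phenyl}-3-(4-methoxyphenyl)propane-1,3-dione F15.
- p-TsOH·H2O in wet toluene (80 °C) closes the pyranone and unmasks the aldehyde, giving 4-(benzyloxy)-3-[5-ethoxy-2-(4-methoxyphenyl)-4-oxo-7-(triisopropylsilyloxy)-4H-chromen-8-yl]benzaldehyde F16.
- CsF and BnBr (DMF) convert F16 into 26.

**Step 13.** Hydroxide may open pyranone ring C'' of 26 (retro-Claisen degradation). The condensation may also be slow because 28 reacts as its phenoxide.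

Fallback: the second pyranone is also made by acyl shift. The fallback sets out from 26 and comes back at 32.
- Pinnick oxidation (NaClO2, NaH2PO4, 2-methyl-2-butene, t-BuOH–H2O) gives 4-(benzyloxy)-3-[7-(benzyloxy)-5-ethoxy-2-(4-methoxyphenyl)-4-oxo-4H-chromen-8-yl]benzoic acid F17.
- Esterification with 28 (EDC·HCl, DMAP, CH2Cl2) gives 2-acetyl-3-(benzyloxy)-5-methoxyphenyl 4-(benzyloxy)-3-[7-(benzyloxy)-5-ethoxy-2-(4-methoxyphenyl)-4-oxo-4H-chromen-8-yl]benzoate F18.
- LiHMDS (THF, −78 → 0 °C) gives 1-[2-(benzyloxy)-6-hydroxy-4-methoxyphenyl]-3-{4-(benzyloxy)-3-[7-(benzyloxy)-5-ethoxy-2-(4-methoxyphenyl)-4-oxo-4H-chromen-8-yl]phenyl}propane-1,3-dione F19.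
- Cyclodehydration (AcOH, H2SO4 cat., 60 °C) gives 32.

**Step 15.** Chloride attack on ethyl is slower than on methyl, so the C5'' ether may cleave incompletely. Forcing conditions risk loss of a methyl ether, C-benzylation of the electron-rich rings by benzyl cations, or acid-promoted opening and reclosure of ring C'' to the 6''-aryl isomer once C5''–OH is free.

Fallback: the deprotection is split into two mechanistically different stages. The fallback sets out from 32 and comes back at 33.
- Hydrogenolysis (H2, Pd/C, THF–MeOH, 25 °C) removes the three benzyl groups to give 5''-O-ethylputraflavone F20.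
- The peri ethyl ether is then cleaved by chelation with AlCl3 (MeCN, reflux) to give 33.

## Further compounds

F1 | step 5 | 2-(benzyloxy)-5-(1,3-dioxolan-2-yl)benzoic acid | OC(=O)c1cc(C2OCCO2)ccc1OCc1ccccc1
F2 | step 5 | 2-[4-(benzyloxy)-3-iodophenyl]-1,3-dioxolane | Ic1cc(C2OCCO2)ccc1OCc1ccccc1
F3 | step 5 | 2-[2-(benzyloxy)-5-(1,3-dioxolan-2-yl)phenyl]-4,4,5,5-tetramethyl-1,3,2-dioxaborolane | CC1(C)OB(OC1(C)C)c1cc(C2OCCO2)ccc1OCc1ccccc1
F4 | step 5 | acacetin, 5,7-dihydroxy-2-(4-methoxyphenyl)-4H-chromen-4-one (purchased) | COc1ccc(-c2cc(=O)c3c(O)cc(O)cc3o2)cc1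
F5 | step 5 | 7-(benzyloxy)-5-hydroxy-2-(4-methoxyphenyl)-4H-chromen-4-one | COc1ccc(-c2cc(=O)c3c(O)cc(OCc4ccccc4)cc3o2)cc1
F6 | step 5 | 7-(benzyloxy)-5-ethoxy-2-(4-methoxyphenyl)-4H-chromen-4-one | COc1ccc(-c2cc(=O)c3c(OCC)cc(OCc4ccccc4)cc3o2)cc1
F7 | step 5 | 7-(benzyloxy)-5-ethoxy-8-iodo-2-(4-methoxyphenyl)-4H-chromen-4-one | COc1ccc(-c2cc(=O)c3c(OCC)cc(OCc4ccccc4)c(I)c3o2)cc1
F8 | step 3 | [2-(benzyloxy)-5-(1,3-dioxolan-2-yl)phenyl]methanol | OCc1cc(C2OCCO2)ccc1OCc1ccccc1
F9 | step 3 | 2-(benzyloxy)-5-(1,3-dioxolan-2-yl)benzaldehyde | O=Cc1cc(C2OCCO2)ccc1OCc1ccccc1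
F10 | step 3 | 2-[4-(benzyloxy)-3-ethynylphenyl]-1,3-dioxolane | C#Cc1cc(C2OCCO2)ccc1OCc1ccccc1
F11 | step 4 | 4,4-dichloro-3-ethoxycyclobut-2-en-1-one | CCOC1=CC(=O)C1(Cl)Cl
F12 | step 7 | 2-[2-(benzyloxy)-5-(1,3-dioxolan-2-yl)phenyl]-5-ethoxy-6-(1-hydroxyethyl)-3-(triisopropylsilyloxy)phenol (racemic) | CC(O)c1c(OCC)cc(O[Si](C(C)C)(C(C)C)C(C)C)c(-c2cc(C3OCCO3)ccc2OCc2ccccc2)c1O
F13 | step 7 | 1-{3-[2-(benzyloxy)-5-(1,3-dioxolan-2-yl)phenyl]-6-ethoxy-2-hydroxy-4-(triisopropylsilyloxy)phenyl}ethan-1-one | CC(=O)c1c(OCC)cc(O[Si](C(C)C)(C(C)C)C(C)C)c(-c2cc(C3OCCO3)ccc2OCc2ccccc2)c1O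
F14 | step 7 | 2-acetyl-6-[2-(benzyloxy)-5-(1,3-dioxolan-2-yl)phenyl]-3-ethoxy-5-(triisopropylsilyloxy)phenyl 4-methoxybenzoate | COc1ccc(cc1)C(=O)Oc1c(C(C)=O)c(OCC)cc(O[Si](C(C)C)(C(C)C)C(C)C)c1-c1cc(C2OCCO2)ccc1OCc1ccccc1
F15 | step 7 | 1-{3-[2-(benzyloxy)-5-(1,3-dioxolan-2-yl)phenyl]-6-ethoxy-2-hydroxy-4-(triisopropylsilyloxy)phenyl}-3-(4-methoxyphenyl)propane-1,3-dione | COc1ccc(cc1)C(=O)CC(=O)c1c(OCC)cc(O[Si](C(C)C)(C(C)C)C(C)C)c(-c2cc(C3OCCO3)ccc2OCc2ccccc2)c1O
F16 | step 7 | 4-(benzyloxy)-3-[5-ethoxy-2-(4-methoxyphenyl)-4-oxo-7-(triisopropylsilyloxy)-4H-chromen-8-yl]benzaldehyde | COc1ccc(-c2cc(=O)c3c(OCC)cc(O[Si](C(C)C)(C(C)C)C(C)C)c(-c4cc(C=O)ccc4OCc4ccccc4)c3o2)cc1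
F17 | step 13 | 4-(benzyloxy)-3-[7-(benzyloxy)-5-ethoxy-2-(4-methoxyphenyl)-4-oxo-4H-chromen-8-yl]benzoic acid | COc1ccc(-c2cc(=O)c3c(OCC)cc(OCc4ccccc4)c(-c4cc(C(=O)O)ccc4OCc4ccccc4)c3o2)cc1
F18 | step 13 | 2-acetyl-3-(benzyloxy)-5-methoxyphenyl 4-(benzyloxy)-3-[7-(benzyloxy)-5-ethoxy-2-(4-methoxyphenyl)-4-oxo-4H-chromen-8-yl]benzoate | COc1ccc(-c2cc(=O)c3c(OCC)cc(OCc4ccccc4)c(-c4cc(C(=O)Oc5cc(OC)cc(OCc6ccccc6)c5C(C)=O)ccc4OCc4ccccc4)c3o2)cc1
F19 | step 13 | 1-[2-(benzyloxy)-6-hydroxy-4-methoxyphenyl]-3-{4-(benzyloxy)-3-[7-(benzyloxy)-5-ethoxy-2-(4-methoxyphenyl)-4-oxo-4H-chromen-8-yl]phenyl}propane-1,3-dione | COc1ccc(-c2cc(=O)c3c(OCC)cc(OCc4ccccc4)c(-c4cc(C(=O)CC(=O)c5c(O)cc(OC)cc5OCc5ccccc5)ccc4OCc4ccccc4)c3o2)cc1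
F20 | step 15 | 5''-O-ethylputraflavone, 2-{3-[5-ethoxy-7-hydroxy-2-(4-methoxyphenyl)-4-oxo-4H-chromen-8-yl]-4-hydroxyphenyl}-5-hydroxy-7-methoxy-4H-chromen-4-one | COc1ccc(-c2cc(=O)c3c(OCC)cc(O)c(-c4cc(-c5cc(=O)c6c(O)cc(OC)cc6o5)ccc4O)c3o2)cc1
A1 | alternative 1 | methyl 2-oxo-3-(2,4,6-trimethoxyphenyl)-2H-pyran-5-carboxylate | COC(=O)C1=COC(=O)C(c2c(OC)cc(OC)cc2OC)=C1
A2 | alternative 1 | 1,1-dimethoxyethene | C=C(OC)OC
A3 | alternative 1 | methyl 4-methoxy-3-(2,4,6-trimethoxyphenyl)benzoate | COC(=O)c1ccc(OC)c(-c2c(OC)cc(OC)cc2OC)c1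
A4 | alternative 2 | 5,7-bis(benzyloxy)-8-[(1Z,3E)-4-methoxy-2-(trimethylsilyloxy)buta-1,3-dienyl]-2-(4-methoxyphenyl)-4H-chromen-4-one | CO/C=C/C(O[Si](C)(C)C)=C/c1c(OCc2ccccc2)cc(OCc2ccccc2)c2c(=O)cc(-c3ccc(OC)cc3)oc12
A5 | alternative 2 | 5-(benzyloxy)-2-ethynyl-7-methoxy-4H-chromen-4-one | C#Cc1cc(=O)c2c(OCc3ccccc3)cc(OC)cc2o1
A6 | alternative 2 | 5,5'',7''-tri-O-benzylputraflavone | COc1ccc(-c2cc(=O)c3c(OCc4ccccc4)cc(OCc4ccccc4)c(-c4cc(-c5cc(=O)c6c(OCc7ccccc7)cc(OC)cc6o5)ccc4O)c3o2)cc1
A7 | alternative 3 | 2-acetyl-3-(benzyloxy)-5-methoxyphenyl 3-[3-acetyl-4,6-bis(benzyloxy)-2-(4-methoxybenzoyloxy)phenyl]-4-(benzyloxy)benzoate | COc1ccc(cc1)C(=O)Oc1c(C(C)=O)c(OCc2ccccc2)cc(OCc2ccccc2)c1-c1cc(ccc1OCc1ccccc1)C(=O)Oc1cc(OC)cc(OCc2ccccc2)c1C(C)=O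
A8 | alternative 3 | biaryl bis(1,3-diketone) with both ortho phenols released | COc1ccc(cc1)C(=O)CC(=O)c1c(O)c(c(OCc2ccccc2)cc1OCc1ccccc1)-c1cc(ccc1OCc1ccccc1)C(=O)CC(=O)c1c(O)cc(OC)cc1OCc1ccccc1
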